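The benzofuran is cut at C3, the furan carbon that joins three different partners: C3a of the oxygenated ring A, C2 with its resorcinol ring B, and the formyl carbon. A symmetric 3,5-dimethoxyphenol carrying the hydroxyisopentyl chain, 2,4-bis(benzyloxy)phenylglyoxal and nitromethane (a formyl-anion equivalent) are merged in one flask: the glyoxal CHO carbon becomes C3, bonded to C3a and to CH2NO2, and the phenol oxygen closes the furan ring onto the ketone (O1–C2). A reductive Nef reaction, carbonyl-directed 4-O-demethylation and hydrogenolysis finish the synthesis.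

Key step: step 6

Remark: Ebenfuran V has no stereogenic element, so the compound itself is the "single enantiomer" and no step sets stereochemistry; the stereocentres of the transient species 9, 11 and 12 are unspecified and vanish on aromatisation.

**Step 1**
Reactants: 1 4-hydroxy-2,6-dimethoxybenzaldehyde
Product: 2 methyl (E)-3-(4-hydroxy-2,6-dimethoxyphenyl)prop-2-enoate
Conditions: Ph3P=CHCO2Me (1.3 equiv), toluene, 110 °C
Reagents that add atoms: methyl (triphenylphosphoranylidene)acetate, COC(=O)C=P(c1ccccc1)(c1ccccc1)c1ccccc1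
Why: Wittig olefination with a stabilised ylide, which tolerates the free phenol and should give the E-cinnamate (the geometry is removed in step 2).

**Step 2**
Reactants: 2 methyl (E)-3-(4-hydroxy-2,6-dimethoxyphenyl)prop-2-enoate
Product: 3 methyl 3-(4-hydroxy-2,6-dimethoxyphenyl)propanoate
Conditions: H2 (1 atm), 10% Pd/C, MeOH, rt
Reagents that add atoms: none
Why: Catalytic hydrogenation of the conjugated C=C bond, under which the arene, the ester and the methyl ethers are inert.

**Step 3**
Reactants: 3 methyl 3-(4-hydroxy-2,6-dimethoxyphenyl)propanoate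
Product: 4 4-(3-hydroxy-3-methylbutyl)-3,5-dimethoxyphenol
Conditions: MeMgBr (4.5 equiv), THF, 0 °C → rt; aq. NH4Cl
Reagents that add atoms: methylmagnesium bromide, C[Mg]Br
Why: Double Grignard addition to the ester gives the tertiary carbinol, with one further equivalent consumed by the phenol, whose magnesium phenoxide is inert.

**Step 4**
Reactants: 5 2,4-dihydroxyacetophenone
Product: 6 1-[2,4-bis(benzyloxy)phenyl]ethanone
Conditions: BnBr (2.4 equiv), K2CO3 (excess), DMF, 70 °C
Reagents that add atoms: benzyl bromide, BrCc1ccccc1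
Why: Williamson ether synthesis, with DMF and heat to alkylate also the hydrogen-bonded 2-OH.

**Step 5**
Reactants: 6 1-[2,4-bis(benzyloxy)phenyl]ethanone
Product: 7 2-[2,4-bis(benzyloxy)phenyl]-2-oxoacetaldehyde
Conditions: SeO2 (1.3 equiv), 1,4-dioxane/H2O (30:1), 100 °C; filter, dry azeotropically with toluene
Reagents that add atoms: selenium dioxide, O=[Se]=O
Why: Riley oxidation of the aryl methyl ketone to the arylglyoxal, which benzyl aryl ethers tolerate.

**Step 6**
Reactants: 4 4-(3-hydroxy-3-methylbutyl)-3,5-dimethoxyphenol; 7 2-[2,4-bis(benzyloxy)phenyl]-2-oxoacetaldehyde; 8 nitromethane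
Product: 13 4-{2-[2,4-bis(benzyloxy)phenyl]-4,6-dimethoxy-3-(nitromethyl)-1-benzofuran-5-yl}-2-methylbutan-2-ol, via nitroaldol 9 (not isolated), via nitroenone 10 (not isolated), via Michael adduct 11 (not isolated), via hemiketal 12 (not isolated)
Conditions: 7, 8 (3 equiv), Et3N (0.1 equiv), THF, 0 °C; evaporate; MsCl (1.05 equiv), Et3N (2.1 equiv), CH2Cl2, −20 °C; TsOH·H2O (0.3 equiv), then 4 (1.0 equiv), 0 °C → rt
Reagents that add atoms: none
Why: Proposed new method: amine-catalysed Henry addition of 8 to the aldehyde carbon of 7 gives 9, and mesylation with E1cB elimination gives the β-nitroenone 10, whose carbon next to the ketone (β to nitro) is attacked by an ortho carbon of the phloroglucinol-type phenol 4 in a Friedel–Crafts conjugate addition, forming C3–C3a in 11. Under the same acid the phenol oxygen adds to the aryl ketone (5-exo-trig hemiketalisation to 12) and water is lost, so the furan ring closes through the O1–C2 bond and becomes aromatic. The closest known reaction types are the three-component condensation of phenols, arylglyoxals and CH-acids such as Meldrum's acid to 2-arylbenzofuran-3-yl derivatives, the Friedel–Crafts alkylation of electron-rich phenols with nitroalkenes, and the acid cyclodehydration of 2-(2-hydroxyaryl)-1-arylethanones. No stereocentre is created in the product, since those of 9, 11 and 12 are erased on elimination and aromatisation. Regioselectivity rests on the substrates: the two ortho carbons of 4 are equivalent by symmetry, the para carbon is blocked by the side chain, and the nitro group as the stronger acceptor directs the phenol to the former aldehyde carbon. Chemoselectivity requires that the nitroenone is complete before the phenol is admitted (no direct phenol–glyoxal condensation) and that the medium stays acidic afterwards (no base-induced loss of HNO2 from 11); nitromethane is removed before mesylation, and catalytic TsOH at or below room temperature should spare the tertiary alcohol.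

**Step 7**
Reactants: 13 4-{2-[2,4-bis(benzyloxy)phenyl]-4,6-dimethoxy-3-(nitromethyl)-1-benzofuran-5-yl}-2-methylbutan-2-ol
Product: 15 2-[2,4-bis(benzyloxy)phenyl]-5-(3-hydroxy-3-methylbutyl)-4,6-dimethoxy-1-benzofuran-3-carbaldehyde, via sodium nitronate 14 (not isolated)
Conditions: NaOMe (1.2 equiv), MeOH/THF, 0 °C; then aq. TiCl3 (4.5 equiv), NH4OAc buffer (pH 5–6), 0 °C → rt
Reagents that add atoms: water, O; sodium methoxide, C[O-].[Na+] (sodium of 14 only)
Why: Nef reaction in its reductive McMurry form, in which nitronate 14 is reduced at nitrogen by Ti(III) and the C=N bond is hydrolysed in the buffer, conditions that are non-oxidising for the electron-rich furan and too weakly acidic to ionise the tertiary alcohol.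

**Step 8**
Reactants: 15 2-[2,4-bis(benzyloxy)phenyl]-5-(3-hydroxy-3-methylbutyl)-4,6-dimethoxy-1-benzofuran-3-carbaldehyde
Product: 16 2-[2,4-bis(benzyloxy)phenyl]-4-hydroxy-5-(3-hydroxy-3-methylbutyl)-6-methoxy-1-benzofuran-3-carbaldehyde
Conditions: MgI2·OEt2 (3 equiv), toluene, 60 °C; aq. NH4Cl
Reagents that add atoms: none
Why: Carbonyl-directed Lewis acid/iodide cleavage of an aryl methyl ether, in which Mg(II) bridges the formyl oxygen and the peri 4-OMe (also twisted by its two ortho neighbours) while iodide removes the methyl group, leaving the unchelated 6-OMe, the benzyl ethers and the tertiary alcohol untouched under neutral conditions.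

**Step 9**
Reactants: 16 2-[2,4-bis(benzyloxy)phenyl]-4-hydroxy-5-(3-hydroxy-3-methylbutyl)-6-methoxy-1-benzofuran-3-carbaldehyde
Product: 17 Ebenfuran V, 2-(2,4-dihydroxyphenyl)-4-hydroxy-5-(3-hydroxy-3-methylbutyl)-6-methoxy-1-benzofuran-3-carbaldehyde
Conditions: H2 (1 atm), 10% Pd/C, EtOAc, rt, stopped after uptake of 2 equiv
Reagents that add atoms: none
Why: Hydrogenolysis of the two aryl benzyl ethers, which should outpace reduction of the formyl group because that group is a hydrogen-bonded vinylogous ester (O1–C2=C3–CH=O), while the tetrasubstituted furan double bond is inert.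

**Compound list**
1 | 4-hydroxy-2,6-dimethoxybenzaldehyde | COc1cc(O)cc(OC)c1C=O | starting material
2 | methyl (E)-3-(4-hydroxy-2,6-dimethoxyphenyl)prop-2-enoate | COC(=O)/C=C/c1c(OC)cc(O)cc1OC | intermediate
3 | methyl 3-(4-hydroxy-2,6-dimethoxyphenyl)propanoate | COC(=O)CCc1c(OC)cc(O)cc1OC | intermediate
4 | 4-(3-hydroxy-3-methylbutyl)-3,5-dimethoxyphenol | COc1cc(O)cc(OC)c1CCC(C)(C)O | intermediate
5 | 2,4-dihydroxyacetophenone | CC(=O)c1ccc(O)cc1O | starting material
6 | 1-[2,4-bis(benzyloxy)phenyl]ethanone | CC(=O)c1ccc(OCc2ccccc2)cc1OCc1ccccc1 | intermediate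
7 | 2-[2,4-bis(benzyloxy)phenyl]-2-oxoacetaldehyde | O=CC(=O)c1ccc(OCc2ccccc2)cc1OCc1ccccc1 | intermediate
8 | nitromethane | C[N+](=O)[O-] | starting material
9 | 1-[2,4-bis(benzyloxy)phenyl]-2-hydroxy-3-nitropropan-1-one (racemic nitroaldol) | O=C(C(O)C[N+](=O)[O-])c1ccc(OCc2ccccc2)cc1OCc1ccccc1 | intermediate
10 | (E)-1-[2,4-bis(benzyloxy)phenyl]-3-nitroprop-2-en-1-one (nitroenone) | O=C(/C=C/[N+](=O)[O-])c1ccc(OCc2ccccc2)cc1OCc1ccccc1 | intermediate
11 | 1-[2,4-bis(benzyloxy)phenyl]-2-[6-hydroxy-3-(3-hydroxy-3-methylbutyl)-2,4-dimethoxyphenyl]-3-nitropropan-1-one (racemic Michael adduct) | COc1cc(O)c(C(C[N+](=O)[O-])C(=O)c2ccc(OCc3ccccc3)cc2OCc2ccccc2)c(OC)c1CCC(C)(C)O | intermediate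
12 | 2-[2,4-bis(benzyloxy)phenyl]-5-(3-hydroxy-3-methylbutyl)-4,6-dimethoxy-3-(nitromethyl)-2,3-dihydro-1-benzofuran-2-ol (hemiketal, racemic diastereomer mixture) | COc1cc2OC(O)(c3ccc(OCc4ccccc4)cc3OCc3ccccc3)C(C[N+](=O)[O-])c2c(OC)c1CCC(C)(C)O | intermediate
13 | 4-{2-[2,4-bis(benzyloxy)phenyl]-4,6-dimethoxy-3-(nitromethyl)-1-benzofuran-5-yl}-2-methylbutan-2-ol | COc1cc2oc(-c3ccc(OCc4ccccc4)cc3OCc3ccccc3)c(C[N+](=O)[O-])c2c(OC)c1CCC(C)(C)O | intermediate
14 | sodium nitronate of 13 (benzofuran-3-yl–CH=N(O)O− Na+) | COc1cc2oc(-c3ccc(OCc4ccccc4)cc3OCc3ccccc3)c(C=[N+]([O-])[O-])c2c(OC)c1CCC(C)(C)O.[Na+] | intermediate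
15 | 2-[2,4-bis(benzyloxy)phenyl]-5-(3-hydroxy-3-methylbutyl)-4,6-dimethoxy-1-benzofuran-3-carbaldehyde | COc1cc2oc(-c3ccc(OCc4ccccc4)cc3OCc3ccccc3)c(C=O)c2c(OC)c1CCC(C)(C)O | intermediate
16 | 2-[2,4-bis(benzyloxy)phenyl]-4-hydroxy-5-(3-hydroxy-3-methylbutyl)-6-methoxy-1-benzofuran-3-carbaldehyde | COc1cc2oc(-c3ccc(OCc4ccccc4)cc3OCc3ccccc3)c(C=O)c2c(O)c1CCC(C)(C)O | intermediate
17 | Ebenfuran V, 2-(2,4-dihydroxyphenyl)-4-hydroxy-5-(3-hydroxy-3-methylbutyl)-6-methoxy-1-benzofuran-3-carbaldehyde (achiral) | COc1cc2oc(-c3ccc(O)cc3O)c(C=O)c2c(O)c1CCC(C)(C)O | target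

**Step count**
Total: 9 steps. Longest linear sequence: 7 steps (steps 1–3, then 6–9); the glyoxal branch (steps 4–5) joins at step 6.

**Steps most likely to fail**

Step 6 (proposed new method). The sequence may be diverted by hydroxyalkylation of the phenol by unconverted glyoxal or by loss of nitrous acid from the open-chain adduct before ring closure. Acid ionisation of the tertiary carbinol or of the benzylic-type C–NO2 bond is a further risk. The fallback uses the known chalcone-rearrangement route to 2-aryl-3-formylbenzofurans; it sets out from 4 and 6 and rejoins at aldehyde 15, bypassing steps 6 and 7. Phenol 4 is ortho-formylated (MgCl2, Et3N, paraformaldehyde, MeCN, reflux) to 6-hydroxy-3-(3-hydroxy-3-methylbutyl)-2,4-dimethoxybenzaldehyde F1. Its phenol is capped (MOMCl, K2CO3, acetone) to give the methoxymethyl ether F2. Claisen–Schmidt condensation with ketone 6 (KOH, EtOH) gives the chalcone F3. Oxidative 1,2-shift of the electron-rich aryl group (PhI(OAc)2, TsOH, MeOH/HC(OMe)3) gives the β-keto dimethyl acetal F4. TsOH in (CF3)2CHOH at 0 °C → rt then removes the MOM group, closes the phenol onto the aryl ketone and unmasks the formyl group to give 15.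

Step 7. The nitro compound may lose nitrite by heterolysis to a furan-stabilised cation, or the reduction may stall at the C=N stage or run on past it. The fallback sets out from 13 and rejoins at 15. The primary nitro group is reduced only as far as the aldoxime F5 with SnCl2/PhSH/Et3N in MeCN. The isolated oxime is then cleaved by exchange with aqueous glyoxylic acid in THF at rt, without a reducing metal.

Step 8. The seven-membered magnesium chelate may be too weak, so that ether cleavage is slow or unselective. Alternatively the Lewis acid may ionise the tertiary carbinol, which then closes a chroman ring onto the freed 4-OH. The fallback sets out from 15 and rejoins at target 17, bypassing steps 8 and 9. The carbinol is masked (TBSOTf, 2,6-lutidine, CH2Cl2) to give the tert-butyldimethylsilyl ether F6. BCl3 with pentamethylbenzene (CH2Cl2, −78 → −30 °C) forms the boron chelate, cleaves the 4-OMe and removes both benzyl groups, giving the silyl-protected triphenol F7. TBAF in THF then releases 17.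

**Further compounds**
F1 | step 6 | 6-hydroxy-3-(3-hydroxy-3-methylbutyl)-2,4-dimethoxybenzaldehyde | COc1cc(O)c(C=O)c(OC)c1CCC(C)(C)O
F2 | step 6 | 3-(3-hydroxy-3-methylbutyl)-2,4-dimethoxy-6-(methoxymethoxy)benzaldehyde | COCOc1cc(OC)c(CCC(C)(C)O)c(OC)c1C=O
F3 | step 6 | (E)-1-[2,4-bis(benzyloxy)phenyl]-3-[3-(3-hydroxy-3-methylbutyl)-2,4-dimethoxy-6-(methoxymethoxy)phenyl]prop-2-en-1-one | COCOc1cc(OC)c(CCC(C)(C)O)c(OC)c1/C=C/C(=O)c1ccc(OCc2ccccc2)cc1OCc1ccccc1
F4 | step 6 | 1-[2,4-bis(benzyloxy)phenyl]-2-[3-(3-hydroxy-3-methylbutyl)-2,4-dimethoxy-6-(methoxymethoxy)phenyl]-3,3-dimethoxypropan-1-one (racemic) | COCOc1cc(OC)c(CCC(C)(C)O)c(OC)c1C(C(OC)OC)C(=O)c1ccc(OCc2ccccc2)cc1OCc1ccccc1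
F5 | step 7 | (E)-2-[2,4-bis(benzyloxy)phenyl]-5-(3-hydroxy-3-methylbutyl)-4,6-dimethoxy-1-benzofuran-3-carbaldehyde oxime | COc1cc2oc(-c3ccc(OCc4ccccc4)cc3OCc3ccccc3)c(/C=N/O)c2c(OC)c1CCC(C)(C)O
F6 | step 8 | 2-[2,4-bis(benzyloxy)phenyl]-5-{3-[(tert-butyldimethylsilyl)oxy]-3-methylbutyl}-4,6-dimethoxy-1-benzofuran-3-carbaldehyde | COc1cc2oc(-c3ccc(OCc4ccccc4)cc3OCc3ccccc3)c(C=O)c2c(OC)c1CCC(C)(C)O[Si](C)(C)C(C)(C)C
F7 | step 8 | 5-{3-[(tert-butyldimethylsilyl)oxy]-3-methylbutyl}-2-(2,4-dihydroxyphenyl)-4-hydroxy-6-methoxy-1-benzofuran-3-carbaldehyde | COc1cc2oc(-c3ccc(O)cc3O)c(C=O)c2c(O)c1CCC(C)(C)O[Si](C)(C)C(C)(C)C
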